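All constants were chosen freely; the run is a simulation.

Read these four flasks as a race between one clock and the time allowed.

common to all: starting material 0.050 M; second substrate 0.0500 M; free catalyst 0.50 mM; time 2.5 min
- Wednesday's: temperature 40 °C
- Saturday's: temperature 10 °C
- Sunday's: temperature 70 °C
- Thursday's: temperature 100 °C

- which flask leads in amount of target, in percent of the starting material charged ("all alike" within 1.5 percentage points) (Wednesday's / Saturday's / Sunday's / Thursday's / all alike)
- how much target is there at the end, in percent of the starting material charged: Wednesday's
- how much target is there at the end, in percent of the starting material charged: Saturday's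
- how much target is there at the end, in percent of the starting material charged: Sunday's
- how much target is there at the end, in percent of the starting material charged: Thursday's

- the constants hold at 40 °C; other temperatures follow from the activation energies and enthalpies

    second substrate + free catalyst ⇌ catalyst intermediate B (K1 = 9.3 M⁻¹, k1 = 16 M⁻¹ s⁻¹, Ea1 = 38.0 kJ mol⁻¹, ΔH1 = −48.0 kJ mol⁻¹)
    target ⇌ isomer of the product (K2 = 0.55, k2 = 0.013 s⁻¹, Ea2 = 78.0 kJ mol⁻¹, ΔH2 = −67.0 kJ mol⁻¹)
    catalyst intermediate A → free catalyst + target (k3 = 3.0 s⁻¹, Ea3 = 71.0 kJ mol⁻¹)
    starting material + free catalyst ⇌ catalyst intermediate A (K4 = 9.4 M⁻¹, k4 = 21 M⁻¹ s⁻¹, Ea4 = 38.0 kJ mol⁻¹, ΔH4 = −33.0 kJ mol⁻¹)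
    catalyst intermediate B → free catalyst + second product (k5 = 1.9 s⁻¹, Ea5 = 71.0 kJ mol⁻¹)
    (constants at 40 °C)

Starting material bound to free catalyst, as catalyst intermediate A, either falls back or releases target. Fall-back, whose activation energy is that of capture less the enthalpy of step 4, and release both carried 71.0 kJ mol⁻¹, so the odds between them stayed alike from flask to flask: I counted 1.74 captures per target. I multiplied that count by the reciprocal of the capture constant times the charged catalyst, which gave 166 s at 40 °C. Bound catalyst captures nothing, so I divided by the free share, reckoned as a steady state at the charged amounts and held for the run. That makes the loss pseudo-first-order. On Wednesday's the free share was 70.3%, giving 3.94 min. This is the clearing time: the time in which unbound starting material falls to 36.8% of its amount.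

My table had a row per flask, with columns for free share, clearing time, target's equilibrium share of target plus isomer, and estimate.

Saturday's row read 35.1% free and 37.0 min to clear, far longer than the 2.5 min allowed. Its isomer step needed 27.4 min, so I skipped the equilibrium column there and estimated 6.53%.

Wednesday's isomer step needed 27.3 s, shorter than its clearing time. So I applied the share 64.5% and estimated 30.3%.

Sunday's row read 89.1%, 52.0 s and 94.5%, which gave 89.2%.

Thursday's row read 95.9%, 16.6 s and 99.1%. Its clock was far inside the time allowed, so its estimate was the equilibrium share, 99.1%. I backed Thursday's.

The forecast also named Thursday's, with 34% for Wednesday's, 6.3% for Saturday's, 90% for Sunday's and 99% for Thursday's. That put it above me on Wednesday's. Its ground for the hot flasks was that “its exothermic equilibrium swings strongly back towards target on heating”.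

The simulation gave Thursday's the lead, with 34.5% on Wednesday's, 6.38% on Saturday's, 90.2% on Sunday's and 99.1% on Thursday's.

Wednesday's unbound starting material ended at 50.5%, against 53.0% from the clearing time 3.94 min. Its target held 69.9% of target plus isomer at the end, above my equilibrium share of 64.5%. Thursday's charge at 75 °C reckoned the same way had a free share of 90.8%, a clearing time of 42.2 s and an equilibrium share of 96.0%. That gave 93.3% target. That neighbouring flask ended with 2.27% starting material, 3.88% isomer and 93.8% target.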